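All runs are calculated for an exercise; the scatter is artificial.

Start from the concentration.

| flask | starting material | remark | time |
|---|---|---|---|
| dawn | 0.035 M | run made earlier |  |
| spring | 0.068 M | run made earlier |  |
| teal | 0.10 M |  | 30 min |
| green | 0.060 M |  | 100 min |

| run | time / min | ring / % | open dimer / % | starting material / % |
|---|---|---|---|---|
| dawn | 1.50 | 2 | 3 | 95 |
| dawn | 3.00 | 5 | 5 | 90 |
| dawn | 5.00 | 4 | 10 | 85 |
| dawn | 8.00 | 10 | 13 | 79 |
| dawn | 12.0 | 12 | 16 | 71 |
| dawn | 20.0 | 20 | 24 | 62 |
| spring | 1.50 | 1 | 6 | 93 |
| spring | 3.00 | 1 | 7 | 87 |
| spring | 5.00 | 5 | 13 | 80 |
| spring | 8.00 | 8 | 22 | 71 |
| spring | 12.0 | 12 | 28 | 64 |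
| spring | 20.0 | 16 | 28 | 51 |

(standard deviation of a reading: 1.5 percentage points)

- percentages count the starting material that a species holds: one open dimer counts as two
- on the list of suspects stand: starting material <-> ring; 2 starting material <-> open dimer

- which one finishes higher in share of ring in all that became ring or open dimer ("neither" within 2 percentage points) (teal / green / neither)
- share of ring in all that became ring or open dimer, teal
- share of ring in all that became ring or open dimer, green

Ring forms from one starting material and open dimer from two, so the forward rate of the first goes as [starting material] and that of the second as its square. Their ratio, the selectivity factor, is therefore a fixed concentration divided by [starting material], and the percentages can give it directly, because they count starting material held.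

The dawn run at 12.0 min and the spring run at 8.00 min both had 71% of the charge left. Multiplying ring over open dimer by the mean [starting material] of that stretch, and setting aside the way back, I read 0.0224 M from dawn and 0.0211 M from spring. Their mean, 0.0218 M, is the crossover concentration: the [starting material] at which both forward paths use starting material equally fast. It is a reading and carries the scatter of 1.5 percentage points.

Of what is forming at any moment, ring takes the crossover concentration over itself plus [starting material]. At the charge this gives 17.9% in teal and 26.6% in green. With half the charge left, it gives 30.4% in teal and 42.1% in green. My own reckoning was teal near 30.4%, and green above 42.1%, since green runs longer, 100 min against 30 min.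

The forecast said green, with 37% for teal and 78% for green, expecting that open dimer in green “drains through starting material into ring”.

The flasks gave green, with 31.9% for teal and 60.7% for green. The forecast had the right flask and stood 5.1 points and 17 points too high.

    starting material ⇌ ring (K = 2.82, k = 2.18 × 10⁻⁴ /s)
    2 starting material ⇌ open dimer (K = 19.0 /M, k = 0.00473 /M/s)

In green at 100 min, [starting material] was 0.0176 M, so the crossover concentration stood at 1.24 times it; the forward ring path then used starting material at 1.3 times the rate of the forward dimer path, against 0.38 at the start, with ring at 42.9% and open dimer at 27.7%. That time is 1.15 half-lives of the slowest mode of green, 86.6 min, and the share reached 84.3% by 1000 min.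

Take a neighbour of green charged with 0.24 M and read at 100 min. The rule gives ring 8.33% of what forms at the charge, and 29.8% with 21% left. The computed share there is 36.0%, with open dimer at 50.3%.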